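**Retrosynthetic overview**
- The lactone (the only ring) is closed last from a 3,5-anti-dihydroxy ester; C5 comes from hydroxyl-directed reduction of a C5 enone, installed by cross-metathesis at C6=C7 with a vinyl ketone made from the commercial (3R) phosphorane.
- C19–C20 and the C20 hydroxymethyl: carboalumination of a C18 alkyne, trans-selective coupling with a 1,1-dibromoalkene, then Br–Li exchange/CH2O; the trimethyl tail comes from (S)-2-methylbutyl bromide and two lactate triflates (SN2 inversion).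
- C16–C17 and the E C14=C15 alkene: [2,3]-Wittig rearrangement of a (Z)-allyl propargyl ether, with chirality relayed from C13 through a Felkin–Anh reduction.
- C11–C12: nickel-electrocatalytic decarboxylative alkenylation joining the (R)-malic acid dioxolanone ester with an (E)-iodoalkene from (S)-glycidol; the iodoalkene is made by a proposed chromium-electrocatalytic iodo-olefination.

Assumption: (S)-glycidol, (R)-malic acid, both ethyl 2-(triflyloxy)propanoates, (S)-1-bromo-2-methylbutane and the (3R) statin phosphorane 31 are taken as purchasable, cheap chiral-pool or bulk chiral materials. Carbon numbers C1–C28 refer to the target chain (C1 = lactone carbonyl).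

**Step 1**
Reactants: 1 (S)-1-bromo-2-methylbutane; 2 ethyl (S)-2-(trifluoromethylsulfonyloxy)propanoate
Product: 4 ethyl (2S,4S)-2,4-dimethylhexanoate, via (S)-2-methylbutylmagnesium bromide 3 (not isolated)
Conditions: Mg, THF; then 2, ZnCl2 (5 mol%), THF, 0 °C
Reagents that add atoms: none
Why: Zinc-catalysed SN2 coupling of an alkyl Grignard reagent with an α-triflyloxy ester; the zincate displaces triflate with inversion, so the (S)-lactate carbon becomes C24 (S), and the ester is not attacked.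

**Step 2**
Reactants: 4 ethyl (2S,4S)-2,4-dimethylhexanoate
Product: 5 (2S,4S)-2,4-dimethylhexan-1-ol
Conditions: LiAlH4, Et2O, 0 °C
Reagents that add atoms: none
Why: Hydride reduction of the ester to the primary alcohol, which leaves both stereocenters untouched.

**Step 3**
Reactants: 5 (2S,4S)-2,4-dimethylhexan-1-ol
Product: 6 (2S,4S)-1-bromo-2,4-dimethylhexane
Conditions: CBr4, PPh3, CH2Cl2, 0 °C
Reagents that add atoms: carbon tetrabromide, BrC(Br)(Br)Br
Why: Appel bromination, an SN2 displacement at the primary CH2 that does not touch the stereocenters.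

**Step 4**
Reactants: 6 (2S,4S)-1-bromo-2,4-dimethylhexane; 7 ethyl (R)-2-(trifluoromethylsulfonyloxy)propanoate
Product: 9 ethyl (2R,4S,6S)-2,4,6-trimethyloctanoate, via (2S,4S)-2,4-dimethylhexylmagnesium bromide 8 (not isolated)
Conditions: Mg, THF; then 7, ZnCl2 (5 mol%), THF, 0 °C
Reagents that add atoms: none
Why: Second zinc-catalysed Grignard/α-triflyloxy ester SN2 coupling; inversion of the (R)-lactate carbon sets C22 (R), anti to C24.

**Step 5**
Reactants: 9 ethyl (2R,4S,6S)-2,4,6-trimethyloctanoate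
Product: 10 (2R,4S,6S)-2,4,6-trimethyloctanal
Conditions: i-Bu2AlH, CH2Cl2, −78 °C
Reagents that add atoms: none
Why: Partial ester reduction; the aluminium hemiacetal is stable at −78 °C and releases the aldehyde on work-up without epimerising the α-centre.

**Step 6**
Reactants: 10 (2R,4S,6S)-2,4,6-trimethyloctanal
Product: 11 (3R,5S,7S)-1,1-dibromo-3,5,7-trimethylnon-1-ene
Conditions: CBr4, PPh3, CH2Cl2, 0 °C
Reagents that add atoms: carbon tetrabromide, BrC(Br)(Br)Br
Why: Ramirez dibromo-olefination (first stage of the Corey–Fuchs reaction), a neutral Wittig-type reaction that preserves the α-stereocenter.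

**Step 7**
Reactants: 12 (S)-glycidol
Product: 13 (R)-pent-4-ene-1,2-diol
Conditions: CH2=CHMgBr (3 equiv), CuI (10 mol%), THF, −30 to 0 °C
Reagents that add atoms: vinylmagnesium bromide, C=C[Mg]Br
Why: Copper-catalysed Grignard opening of the epoxide at the terminal CH2 (SN2); the carbinol carbon is not touched, so (S)-glycidol delivers C9 with the target configuration.

**Step 8**
Reactants: 13 (R)-pent-4-ene-1,2-diol
Product: 14 (R)-1,2-bis(triethylsilyloxy)pent-4-ene
Conditions: Et3SiCl, imidazole, DMF, 0 °C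
Reagents that add atoms: chlorotriethylsilane, CC[Si](Cl)(CC)CC
Why: Standard silylation of both hydroxyl groups.

**Step 9**
Reactants: 14 (R)-1,2-bis(triethylsilyloxy)pent-4-ene
Product: 15 (R)-2-(triethylsilyloxy)pent-4-enal
Conditions: (COCl)2, DMSO, CH2Cl2, −78 to −30 °C; Et3N
Reagents that add atoms: none
Why: Swern oxidation in which activated DMSO cleaves and oxidises the primary triethylsilyl ether directly while the secondary one survives; the α-centre is not epimerised at low temperature.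

**Step 10**
Reactants: 15 (R)-2-(triethylsilyloxy)pent-4-enal
Product: 16 (1E,3R)-1-iodo-3-(triethylsilyloxy)hexa-1,5-diene
Conditions: CHI3, CrCl3 (15 mol%), Me3SiCl, n-Bu4NClO4, THF/1,4-dioxane, undivided cell, Mg anode, carbon-felt cathode, constant current, 0 °C
Reagents that add atoms: iodoform, IC(I)I
Why: Proposed new method: chromium-electrocatalytic Takai–Utimoto iodo-olefination, in which trivalent chromium is reduced at the cathode to divalent chromium, which converts CHI3 into the geminal dichromium species ICH(Cr)2 that adds to the aldehyde and eliminates to the (E)-iodoalkene (forming C10=C11 with E geometry), while Me3SiCl cleaves the Cr–O by-product so chromium can be re-reduced; the closest known reactions are the stoichiometric CrCl2 Takai–Utimoto olefination and the chromium-catalytic electrochemical Nozaki–Hiyama–Kishi coupling, and C9 is a spectator.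

**Step 11**
Reactants: 17 (R)-malic acid
Product: 18 2-[(4R)-2,2-dimethyl-5-oxo-1,3-dioxolan-4-yl]acetic acid
Conditions: Me2C(OMe)2, p-TsOH (cat.), rt
Reagents that add atoms: 2,2-dimethoxypropane, COC(C)(C)OC
Why: Acid-catalysed acetonide formation across the α-hydroxy acid gives the five-membered dioxolanone and leaves the β-carboxyl free, with no bond to the stereocenter broken.

**Step 12**
Reactants: 18 2-[(4R)-2,2-dimethyl-5-oxo-1,3-dioxolan-4-yl]acetic acid
Product: 19 1,3-dioxoisoindolin-2-yl 2-[(4R)-2,2-dimethyl-5-oxo-1,3-dioxolan-4-yl]acetate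
Conditions: N-hydroxyphthalimide, i-PrN=C=N-i-Pr, DMAP (cat.), CH2Cl2, rt
Reagents that add atoms: N-hydroxyphthalimide, ON1C(=O)c2ccccc2C1=O
Why: Carbodiimide (Steglich-type) esterification to the redox-active N-acyloxyphthalimide.

**Step 13**
Reactants: 16 (1E,3R)-1-iodo-3-(triethylsilyloxy)hexa-1,5-diene; 19 1,3-dioxoisoindolin-2-yl 2-[(4R)-2,2-dimethyl-5-oxo-1,3-dioxolan-4-yl]acetate
Product: 20 (5R)-2,2-dimethyl-5-[(2E,4R)-4-(triethylsilyloxy)hepta-2,6-dien-1-yl]-1,3-dioxolan-4-one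
Conditions: NiCl2·glyme (10 mol%), 2,2′-bipyridine (10 mol%), AgNO3 (0.3 equiv), LiCl, DMF, Mg anode, reticulated vitreous carbon cathode, constant current, rt
Reagents that add atoms: none
Why: Nickel-electrocatalysed decarboxylative alkenylation (reductive cross-electrophile coupling of a redox-active ester): zerovalent nickel formed at the cathode inserts into the C–I bond, the primary radical released from 19 is captured, and reductive elimination forms C11–C12 with retention of the E geometry; the radical is flanked only by an acetal oxygen and a lactone carbonyl, so it does not rearrange, and C9 and C13 are spectators.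

**Step 14**
Reactants: 20 (5R)-2,2-dimethyl-5-[(2E,4R)-4-(triethylsilyloxy)hepta-2,6-dien-1-yl]-1,3-dioxolan-4-one
Product: 21 (2Z,5R,7E,9R)-5-hydroxy-9-(triethylsilyloxy)dodeca-2,7,11-trien-4-one
Conditions: (Z)-CH3CH=CHBr, t-BuLi, Et2O, −78 °C; CeCl3, THF; then 20, −78 °C; aq. NH4Cl
Reagents that add atoms: (Z)-1-bromopropene, C/C=C\Br
Why: Acyl substitution on the 1,3-dioxolan-4-one by the alkenyl-lithium/cerium reagent; the tetrahedral adduct collapses only on work-up (loss of acetone), so only one equivalent adds, the Z geometry of the alkenyllithium is retained, and CeCl3 suppresses enolisation at C13.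

**Step 15**
Reactants: 21 (2Z,5R,7E,9R)-5-hydroxy-9-(triethylsilyloxy)dodeca-2,7,11-trien-4-one
Product: 22 (2Z,5R,7E,9R)-9-(triethylsilyloxy)-5-(triisopropylsilyloxy)dodeca-2,7,11-trien-4-one
Conditions: i-Pr3SiOTf, 2,6-lutidine, CH2Cl2, −78 to 0 °C
Reagents that add atoms: triisopropylsilyl triflate, CC(C)[Si](OS(=O)(=O)C(F)(F)F)(C(C)C)C(C)C
Why: Silylation of the α-hydroxy ketone with a non-nucleophilic base, which leaves the Z-enone intact and installs a bulky, non-chelating group for the next step.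

**Step 16**
Reactants: 22 (2Z,5R,7E,9R)-9-(triethylsilyloxy)-5-(triisopropylsilyloxy)dodeca-2,7,11-trien-4-one
Product: 23 (2Z,4R,5R,7E,9R)-9-(triethylsilyloxy)-5-(triisopropylsilyloxy)dodeca-2,7,11-trien-4-ol
Conditions: LiBH(s-Bu)3, THF, −78 °C
Reagents that add atoms: none
Why: Felkin–Anh (polar) 1,2-reduction of the α-silyloxy ketone by the bulky hydride, which attacks anti to the C13–O bond and gives the syn alcohol, so C14 (R, later sacrificed) is set by the malic acid centre C13.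

**Step 17**
Reactants: 23 (2Z,4R,5R,7E,9R)-9-(triethylsilyloxy)-5-(triisopropylsilyloxy)dodeca-2,7,11-trien-4-ol
Product: 24 (2Z,4R,5R,7E,9R)-4-(prop-2-yn-1-yloxy)-9-(triethylsilyloxy)-5-(triisopropylsilyloxy)dodeca-2,7,11-triene
Conditions: NaH, HC≡CCH2Br, n-Bu4NI (cat.), THF/DMF, 0 °C
Reagents that add atoms: propargyl bromide, C#CCBr
Why: Williamson etherification; the bulky triisopropylsilyl group on the neighbouring oxygen was chosen to suppress 1,2-silyl migration in the alkoxide.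

**Step 18**
Reactants: 24 (2Z,4R,5R,7E,9R)-4-(prop-2-yn-1-yloxy)-9-(triethylsilyloxy)-5-(triisopropylsilyloxy)dodeca-2,7,11-triene
Product: 26 (3R,4S,5E,7R,9E,11R)-4-methyl-11-(triethylsilyloxy)-7-(triisopropylsilyloxy)tetradeca-5,9,13-trien-1-yn-3-ol, via dilithiated propargyl ether 25 (not isolated)
Conditions: n-BuLi (2.3 equiv), THF, −78 °C
Reagents that add atoms: none
Why: [2,3]-Wittig rearrangement of the (Z)-allyl propargyl ether through the envelope transition state with the alkynyl group exo; suprafacial chirality transfer from C14 sets C16 (S) and C17 (R) (syn) and the E C14=C15 alkene, forming the C16–C17 bond.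

**Step 19**
Reactants: 26 (3R,4S,5E,7R,9E,11R)-4-methyl-11-(triethylsilyloxy)-7-(triisopropylsilyloxy)tetradeca-5,9,13-trien-1-yn-3-ol; 11 (3R,5S,7S)-1,1-dibromo-3,5,7-trimethylnon-1-ene
Product: 28 (4R,5E,8R,9E,11S,12R,13E,15Z,17R,19S,21S)-15-bromo-11,13,17,19,21-pentamethyl-4-(triethylsilyloxy)-8-(triisopropylsilyloxy)tricosa-1,5,9,13,15-pentaen-12-ol, via alkenylalane 27 (not isolated)
Conditions: Me3Al, Cp2ZrCl2 (0.3 equiv), CH2Cl2, 0 °C to rt; excess Me3Al removed in vacuo; then 11, ZnCl2, PdCl2(DPEphos) (5 mol%), THF, rt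
Reagents that add atoms: trimethylaluminium, C[Al](C)C
Why: Zirconium-catalysed syn-carboalumination (Negishi) of the terminal alkyne gives the (E)-2-methylalkenylalane, which undergoes palladium-catalysed Negishi-type coupling selectively at the less hindered bromide trans to the alkyl chain of the 1,1-dibromoalkene, with retention on both partners (C18=C19 E, C19 trans to C22).

**Step 20**
Reactants: 28 (4R,5E,8R,9E,11S,12R,13E,15Z,17R,19S,21S)-15-bromo-11,13,17,19,21-pentamethyl-4-(triethylsilyloxy)-8-(triisopropylsilyloxy)tricosa-1,5,9,13,15-pentaen-12-ol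
Product: 30 (4R,5E,8R,9E,11S,12R,13E,15Z,17R,19S,21S)-15-(hydroxymethyl)-11,13,17,19,21-pentamethyl-4-(triethylsilyloxy)-8-(triisopropylsilyloxy)tricosa-1,5,9,13,15-pentaen-12-ol, via dienyllithium 29 (not isolated)
Conditions: t-BuLi (3.3 equiv), Et2O, −78 °C; (CH2O)n, −78 to 0 °C
Reagents that add atoms: formaldehyde (as paraformaldehyde), C=O
Why: Bromine–lithium exchange with retention of alkene geometry, then hydroxymethylation by formaldehyde, which places the CH2OH cis to C22.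

**Step 21**
Reactants: 31 methyl (3R)-3-(tert-butyldimethylsilyloxy)-5-oxo-6-(triphenyl-λ5-phosphanylidene)hexanoate
Product: 32 methyl (3R)-3-(tert-butyldimethylsilyloxy)-5-oxohept-6-enoate
Conditions: aq. CH2O, CH2Cl2, rt
Reagents that add atoms: formaldehyde, C=O
Why: Wittig methylenation of formaldehyde by the stabilised acyl ylide gives the vinyl ketone, and C3 is untouched.

**Step 22**
Reactants: 30 (4R,5E,8R,9E,11S,12R,13E,15Z,17R,19S,21S)-15-(hydroxymethyl)-11,13,17,19,21-pentamethyl-4-(triethylsilyloxy)-8-(triisopropylsilyloxy)tricosa-1,5,9,13,15-pentaen-12-ol; 32 methyl (3R)-3-(tert-butyldimethylsilyloxy)-5-oxohept-6-enoate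
Product: 33 methyl (3R,6E,9R,10E,13R,14E,16S,17R,18E,20Z,22R,24S,26S)-3-(tert-butyldimethylsilyloxy)-17-hydroxy-20-(hydroxymethyl)-16,18,22,24,26-pentamethyl-5-oxo-9-(triethylsilyloxy)-13-(triisopropylsilyloxy)octacosa-6,10,14,18,20-pentaenoate
Conditions: second-generation Hoveyda–Grubbs catalyst (10 mol%), 32 (3 equiv), CH2Cl2, 40 °C
Reagents that add atoms: none
Why: Olefin cross-metathesis between the only terminal alkene of 30 and the electron-poor vinyl ketone gives the E-enone; the internal, allylically substituted and trisubstituted alkenes react much more slowly.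

**Step 23**
Reactants: 33 (name as in step 22)
Product: 34 methyl (3R,6E,9R,10E,13R,14E,16S,17R,18E,20Z,22R,24S,26S)-3,9,13,17-tetrahydroxy-20-(hydroxymethyl)-16,18,22,24,26-pentamethyl-5-oxooctacosa-6,10,14,18,20-pentaenoate
Conditions: HF·pyridine, pyridine, THF, 0 °C to rt
Reagents that add atoms: none
Why: Fluoride cleavage of all three silyl ethers under buffered acidic conditions, which avoids base-induced β-elimination of the β-hydroxy enone.

**Step 24**
Reactants: 34 (name as in step 23)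
Product: 35 methyl (3R,5R,6E,9R,10E,13R,14E,16S,17R,18E,20Z,22R,24S,26S)-3,5,9,13,17-pentahydroxy-20-(hydroxymethyl)-16,18,22,24,26-pentamethyloctacosa-6,10,14,18,20-pentaenoate
Conditions: Me4NBH(OAc)3, MeCN/AcOH, −30 °C
Reagents that add atoms: none
Why: Evans–Saksena hydroxyl-directed 1,2-reduction; hydride is delivered intramolecularly from the C3-bound acetoxyborohydride through a chair transition state, giving the 1,3-anti diol and so C5 (R).

**Step 25**
Reactants: 35 (name as in step 24)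
Product: 36 (4R,6R)-4-hydroxy-6-[(1E,4R,5E,8R,9E,11S,12R,13E,15Z,17R,19S,21S)-4,8,12-trihydroxy-15-(hydroxymethyl)-11,13,17,19,21-pentamethyltricosa-1,5,9,13,15-pentaen-1-yl]oxan-2-one (CNP0353667.1)
Conditions: PPTS (cat.), benzene, 40 °C
Reagents that add atoms: none
Why: Acid-catalysed lactonisation of the δ-hydroxy ester to the six-membered lactone with retention at C5, giving the cis-4,6-disubstituted ring.

**Compound list**

1 | (S)-1-bromo-2-methylbutane | CC[C@H](C)CBr | starting material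
2 | ethyl (S)-2-(trifluoromethylsulfonyloxy)propanoate | C[C@H](OS(=O)(=O)C(F)(F)F)C(=O)OCC | starting material
3 | (S)-2-methylbutylmagnesium bromide | CC[C@H](C)C[Mg]Br | intermediate
4 | ethyl (2S,4S)-2,4-dimethylhexanoate | CC[C@H](C)C[C@H](C)C(=O)OCC | intermediate
5 | (2S,4S)-2,4-dimethylhexan-1-ol | CC[C@H](C)C[C@H](C)CO | intermediate
6 | (2S,4S)-1-bromo-2,4-dimethylhexane | CC[C@H](C)C[C@H](C)CBr | intermediate
7 | ethyl (R)-2-(trifluoromethylsulfonyloxy)propanoate | C[C@@H](OS(=O)(=O)C(F)(F)F)C(=O)OCC | starting material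
8 | (2S,4S)-2,4-dimethylhexylmagnesium bromide | CC[C@H](C)C[C@H](C)C[Mg]Br | intermediate
9 | ethyl (2R,4S,6S)-2,4,6-trimethyloctanoate | CC[C@H](C)C[C@H](C)C[C@@H](C)C(=O)OCC | intermediate
10 | (2R,4S,6S)-2,4,6-trimethyloctanal | CC[C@H](C)C[C@H](C)C[C@@H](C)C=O | intermediate
11 | (3R,5S,7S)-1,1-dibromo-3,5,7-trimethylnon-1-ene | CC[C@H](C)C[C@H](C)C[C@@H](C)C=C(Br)Br | intermediate
12 | (S)-glycidol | OC[C@H]1CO1 | starting material
13 | (R)-pent-4-ene-1,2-diol | OC[C@H](O)CC=C | intermediate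
14 | (R)-1,2-bis(triethylsilyloxy)pent-4-ene | CC[Si](CC)(CC)OC[C@H](O[Si](CC)(CC)CC)CC=C | intermediate
15 | (R)-2-(triethylsilyloxy)pent-4-enal | O=C[C@H](O[Si](CC)(CC)CC)CC=C | intermediate
16 | (1E,3R)-1-iodo-3-(triethylsilyloxy)hexa-1,5-diene | I/C=C/[C@H](O[Si](CC)(CC)CC)CC=C | intermediate
17 | (R)-malic acid | OC(=O)[C@H](O)CC(O)=O | starting material
18 | 2-[(4R)-2,2-dimethyl-5-oxo-1,3-dioxolan-4-yl]acetic acid | OC(=O)C[C@H]1OC(C)(C)OC1=O | intermediate
19 | 1,3-dioxoisoindolin-2-yl 2-[(4R)-2,2-dimethyl-5-oxo-1,3-dioxolan-4-yl]acetate | O=C(C[C@H]1OC(C)(C)OC1=O)ON1C(=O)c2ccccc2C1=O | intermediate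
20 | (5R)-2,2-dimethyl-5-[(2E,4R)-4-(triethylsilyloxy)hepta-2,6-dien-1-yl]-1,3-dioxolan-4-one | O=C1OC(C)(C)O[C@@H]1C/C=C/[C@H](O[Si](CC)(CC)CC)CC=C | intermediate
21 | (2Z,5R,7E,9R)-5-hydroxy-9-(triethylsilyloxy)dodeca-2,7,11-trien-4-one | C/C=C\C(=O)[C@H](O)C/C=C/[C@H](O[Si](CC)(CC)CC)CC=C | intermediate
22 | (2Z,5R,7E,9R)-9-(triethylsilyloxy)-5-(triisopropylsilyloxy)dodeca-2,7,11-trien-4-one | C/C=C\C(=O)[C@H](O[Si](C(C)C)(C(C)C)C(C)C)C/C=C/[C@H](O[Si](CC)(CC)CC)CC=C | intermediate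
23 | (2Z,4R,5R,7E,9R)-9-(triethylsilyloxy)-5-(triisopropylsilyloxy)dodeca-2,7,11-trien-4-ol | C/C=C\[C@@H](O)[C@H](O[Si](C(C)C)(C(C)C)C(C)C)C/C=C/[C@H](O[Si](CC)(CC)CC)CC=C | intermediate
24 | (2Z,4R,5R,7E,9R)-4-(prop-2-yn-1-yloxy)-9-(triethylsilyloxy)-5-(triisopropylsilyloxy)dodeca-2,7,11-triene | C/C=C\[C@@H](OCC#C)[C@H](O[Si](C(C)C)(C(C)C)C(C)C)C/C=C/[C@H](O[Si](CC)(CC)CC)CC=C | intermediate
25 | dilithiated propargyl ether of 24 (lithium acetylide plus propargylic carbanion) | C/C=C\[C@@H](OC([Li])C#C[Li])[C@H](O[Si](C(C)C)(C(C)C)C(C)C)C/C=C/[C@H](O[Si](CC)(CC)CC)CC=C | intermediate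
26 | (3R,4S,5E,7R,9E,11R)-4-methyl-11-(triethylsilyloxy)-7-(triisopropylsilyloxy)tetradeca-5,9,13-trien-1-yn-3-ol | C#C[C@H](O)[C@@H](C)/C=C/[C@H](O[Si](C(C)C)(C(C)C)C(C)C)C/C=C/[C@H](O[Si](CC)(CC)CC)CC=C | intermediate
27 | (E)-2-methylalkenyl(dimethyl)alane of 26, O-dimethylaluminium alkoxide | C[Al](C)/C=C(\C)[C@H](O[Al](C)C)[C@@H](C)/C=C/[C@H](O[Si](C(C)C)(C(C)C)C(C)C)C/C=C/[C@H](O[Si](CC)(CC)CC)CC=C | intermediate
28 | (4R,5E,8R,9E,11S,12R,13E,15Z,17R,19S,21S)-15-bromo-11,13,17,19,21-pentamethyl-4-(triethylsilyloxy)-8-(triisopropylsilyloxy)tricosa-1,5,9,13,15-pentaen-12-ol | CC[C@H](C)C[C@H](C)C[C@@H](C)/C=C(Br)/C=C(\C)[C@H](O)[C@@H](C)/C=C/[C@H](O[Si](C(C)C)(C(C)C)C(C)C)C/C=C/[C@H](O[Si](CC)(CC)CC)CC=C | intermediate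
29 | C15-lithio derivative of 28, lithium alkoxide | CC[C@H](C)C[C@H](C)C[C@@H](C)/C=C([Li])/C=C(\C)[C@H](O[Li])[C@@H](C)/C=C/[C@H](O[Si](C(C)C)(C(C)C)C(C)C)C/C=C/[C@H](O[Si](CC)(CC)CC)CC=C | intermediate
30 | (4R,5E,8R,9E,11S,12R,13E,15Z,17R,19S,21S)-15-(hydroxymethyl)-11,13,17,19,21-pentamethyl-4-(triethylsilyloxy)-8-(triisopropylsilyloxy)tricosa-1,5,9,13,15-pentaen-12-ol | CC[C@H](C)C[C@H](C)C[C@@H](C)/C=C(CO)/C=C(\C)[C@H](O)[C@@H](C)/C=C/[C@H](O[Si](C(C)C)(C(C)C)C(C)C)C/C=C/[C@H](O[Si](CC)(CC)CC)CC=C | intermediate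
31 | methyl (3R)-3-(tert-butyldimethylsilyloxy)-5-oxo-6-(triphenyl-λ5-phosphanylidene)hexanoate | COC(=O)C[C@H](O[Si](C)(C)C(C)(C)C)CC(=O)C=P(c1ccccc1)(c1ccccc1)c1ccccc1 | starting material
32 | methyl (3R)-3-(tert-butyldimethylsilyloxy)-5-oxohept-6-enoate | COC(=O)C[C@H](O[Si](C)(C)C(C)(C)C)CC(=O)C=C | intermediate
33 | methyl (3R,6E,9R,10E,13R,14E,16S,17R,18E,20Z,22R,24S,26S)-3-(tert-butyldimethylsilyloxy)-17-hydroxy-20-(hydroxymethyl)-16,18,22,24,26-pentamethyl-5-oxo-9-(triethylsilyloxy)-13-(triisopropylsilyloxy)octacosa-6,10,14,18,20-pentaenoate | CC[C@H](C)C[C@H](C)C[C@@H](C)/C=C(CO)/C=C(\C)[C@H](O)[C@@H](C)/C=C/[C@H](O[Si](C(C)C)(C(C)C)C(C)C)C/C=C/[C@H](O[Si](CC)(CC)CC)C/C=C/C(=O)C[C@@H](O[Si](C)(C)C(C)(C)C)CC(=O)OC | intermediate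
34 | methyl (3R,6E,9R,10E,13R,14E,16S,17R,18E,20Z,22R,24S,26S)-3,9,13,17-tetrahydroxy-20-(hydroxymethyl)-16,18,22,24,26-pentamethyl-5-oxooctacosa-6,10,14,18,20-pentaenoate | CC[C@H](C)C[C@H](C)C[C@@H](C)/C=C(CO)/C=C(\C)[C@H](O)[C@@H](C)/C=C/[C@H](O)C/C=C/[C@H](O)C/C=C/C(=O)C[C@@H](O)CC(=O)OC | intermediate
35 | methyl (3R,5R,6E,9R,10E,13R,14E,16S,17R,18E,20Z,22R,24S,26S)-3,5,9,13,17-pentahydroxy-20-(hydroxymethyl)-16,18,22,24,26-pentamethyloctacosa-6,10,14,18,20-pentaenoate | CC[C@H](C)C[C@H](C)C[C@@H](C)/C=C(CO)/C=C(\C)[C@H](O)[C@@H](C)/C=C/[C@H](O)C/C=C/[C@H](O)C/C=C/[C@H](O)C[C@@H](O)CC(=O)OC | intermediate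
36 | (4R,6R)-4-hydroxy-6-[(1E,4R,5E,8R,9E,11S,12R,13E,15Z,17R,19S,21S)-4,8,12-trihydroxy-15-(hydroxymethyl)-11,13,17,19,21-pentamethyltricosa-1,5,9,13,15-pentaen-1-yl]oxan-2-one | CC[C@H](C)C[C@H](C)C[C@@H](C)/C=C(/C=C(\C)[C@H](O)[C@@H](C)/C=C/[C@H](O)C/C=C/[C@H](O)C/C=C/[C@H]1C[C@@H](O)CC(=O)O1)CO | target

**Totals**
Total step count: 25.
Longest linear sequence: 16 steps (7–10, 13–20, 22–25).

**Three steps most likely to fail**

Step 10 (the proposed new method). Direct cathodic reduction of CHI3 or poor chromium turnover could starve the geminal dichromium pathway. The fallback sets out from 15 and comes back at 16. Boron-Wittig olefination of 15 with lithiated bis(pinacolboryl)methane (CH2(Bpin)2, lithium 2,2,6,6-tetramethylpiperidide, THF, −78 °C) gives 2-[(1E,3R)-3-(triethylsilyloxy)hexa-1,5-dien-1-yl]-4,4,5,5-tetramethyl-1,3,2-dioxaborolane F1. Iododeboronation with retention (NaOH, then I2, THF/H2O) then gives 16.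

Step 16. The bulky hydride may add 1,4 to the Z-enone, or the Felkin–Anh selectivity may be modest, and this centre controls C16 and C17. The fallback sets out from 20 and comes back at 23, using an alkyne as a surrogate for the Z-alkene. 1-Propynyllithium with CeCl3 adds to 20 to give (5R,7E,9R)-5-hydroxy-9-(triethylsilyloxy)dodeca-7,11-dien-2-yn-4-one F2. Silylation (i-Pr3SiOTf, 2,6-lutidine) gives (5R,7E,9R)-9-(triethylsilyloxy)-5-(triisopropylsilyloxy)dodeca-7,11-dien-2-yn-4-one F3. LiBH(s-Bu)3 reduces the ynone cleanly 1,2 under the same Felkin–Anh control to (4R,5R,7E,9R)-9-(triethylsilyloxy)-5-(triisopropylsilyloxy)dodeca-7,11-dien-2-yn-4-ol F4. Zinc dust activated with Cu(OAc)2 and AgNO3 in MeOH/H2O semi-reduces the propargylic alkyne to the (Z)-alkene 23 without touching the other alkenes.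

Step 19. The one-pot carboalumination and trans-selective coupling must tolerate a free aluminium alkoxide, and methyl transfer or double coupling could compete. The fallback sets out from 11 and 26 and comes back at 30, so that 28 and step 20 are not needed. n-BuLi (2 equiv) then (CH2O)n converts 11 into (4R,6S,8S)-4,6,8-trimethyldec-2-yn-1-ol F5. Syn-hydrostannation (n-Bu3SnH, PdCl2(PPh3)2, THF) puts tin on the carbinol-side carbon and gives (2E,4R,6S,8S)-4,6,8-trimethyl-2-(tributylstannyl)dec-2-en-1-ol F6. Separately, 26 is carboaluminated (Me3Al, Cp2ZrCl2) and quenched with I2 to give (1E,3R,4S,5E,7R,9E,11R)-1-iodo-2,4-dimethyl-11-(triethylsilyloxy)-7-(triisopropylsilyloxy)tetradeca-1,5,9,13-tetraen-3-ol F7. Stille coupling of F6 with F7 (Pd2(dba)3, AsPh3, CuI, DMF, rt) gives 30.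

**Further compounds**

F1 | step 10 | 2-[(1E,3R)-3-(triethylsilyloxy)hexa-1,5-dien-1-yl]-4,4,5,5-tetramethyl-1,3,2-dioxaborolane | CC1(C)OB(/C=C/[C@H](O[Si](CC)(CC)CC)CC=C)OC1(C)C
F2 | step 16 | (5R,7E,9R)-5-hydroxy-9-(triethylsilyloxy)dodeca-7,11-dien-2-yn-4-one | CC#CC(=O)[C@H](O)C/C=C/[C@H](O[Si](CC)(CC)CC)CC=C
F3 | step 16 | (5R,7E,9R)-9-(triethylsilyloxy)-5-(triisopropylsilyloxy)dodeca-7,11-dien-2-yn-4-one | CC#CC(=O)[C@H](O[Si](C(C)C)(C(C)C)C(C)C)C/C=C/[C@H](O[Si](CC)(CC)CC)CC=C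
F4 | step 16 | (4R,5R,7E,9R)-9-(triethylsilyloxy)-5-(triisopropylsilyloxy)dodeca-7,11-dien-2-yn-4-ol | CC#C[C@@H](O)[C@H](O[Si](C(C)C)(C(C)C)C(C)C)C/C=C/[C@H](O[Si](CC)(CC)CC)CC=C
F5 | step 19 | (4R,6S,8S)-4,6,8-trimethyldec-2-yn-1-ol | CC[C@H](C)C[C@H](C)C[C@@H](C)C#CCO
F6 | step 19 | (2E,4R,6S,8S)-4,6,8-trimethyl-2-(tributylstannyl)dec-2-en-1-ol | CC[C@H](C)C[C@H](C)C[C@@H](C)/C=C(CO)/[Sn](CCCC)(CCCC)CCCC
F7 | step 19 | (1E,3R,4S,5E,7R,9E,11R)-1-iodo-2,4-dimethyl-11-(triethylsilyloxy)-7-(triisopropylsilyloxy)tetradeca-1,5,9,13-tetraen-3-ol | I/C=C(\C)[C@H](O)[C@@H](C)/C=C/[C@H](O[Si](C(C)C)(C(C)C)C(C)C)C/C=C/[C@H](O[Si](CC)(CC)CC)CC=C
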